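**Analysis of the target**

The target is an isoflavone: a 5,7-dihydroxy-4H-chromen-4-one (rings A and C) that carries a third benzene ring, ring B, on C3. Ring B is substituted on four adjacent carbons: C1' is bonded to C3, C2' bears a free hydroxyl, and a dihydropyran (ring D) is fused across C3'–C4', with its oxygen on C4', its benzylic carbon C4'' on C3' and two methyl groups on C2''. The only stereocentre is the secondary carbinol C3'' (S). With no second stereocentre to relay from, its configuration has to come from a chiral catalyst or reagent. Sensitive groups are the chromone (C2 is opened by hydroxide and amines, C2=C3 can be reduced), four phenols, and a carbinol next to a tertiary aryl ether that can ionise, dehydrate or rearrange in strong acid. The hard part is ring B: O2' and O4' both flank C3', only O4' may enter ring D, and C1' must be marked for the biaryl bond on the side of O2'. Electrophilic substitution cannot be trusted to tell the two open positions of a 2,6-dioxygenated benzyl unit apart, because each is ortho to one oxygen and para to the other. The strategy rests on ring D: C3'' lies between benzylic C4'' and the oxygen-bearing C2''. C3'' and C2'' (with its methyl) are therefore the hydroxylated carbon and the carbonyl carbon of hydroxyacetone (10), and C4'' is the exocyclic carbon of an ortho-quinone methide on C3' conjugated to O4'.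

**Retrosynthetic reasoning**

Target 22 to tribenzyl ether 21. The three phenols of 22 are masked as benzyl ethers and freed in the last step by hydrogenolysis. Benzyl survives carbonate, organoaluminium and palladium chemistry, and one neutral final step avoids acid or base on the finished isoflavone. The secondary alcohol is carried free, because none of the reagents after its formation attacks it.

21 to boronate 16 and iodochromone 20. The C3–C1' bond is cut. This divides the molecule into the achiral rings A and C and the chiral rings B and D, and joins them late by a Suzuki coupling between two sp2 carbons. Boron is placed on ring B and iodine on the chromone, because 20 is made in three steps from 17 through 18 and 19. The coupling has to work next to one ortho benzyloxy group under a base mild enough for the chromone.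

16 to bromide 15. The C–B bond comes from the C–Br bond by palladium-catalysed borylation, so that the halogen placed on ring B at the outset serves as the marker for C1'.

15 to methyl ketal 14 to hemiketal 13. The second methyl group on C2'' is cut off. It must come last, because the annulation needs a carbonyl carbon at C2''. The hemiketal cannot be methylated as such: its metal alkoxide reverts to ketone 12, and methyl addition to 12 would leave ring D open. The hydroxyl is therefore exchanged for methoxy, so that an exocyclic group leaves and the ring oxygen stays.

13 to sulfone 9 and hydroxyacetone 10. This is the key disconnection: C4''–C3'' and O4'–C2'' are cut together. Both bonds and the stereocentre are formed in one catalytic operation from an achiral arene and a three-carbon ketone, and no oxidation of ring D is needed afterwards. The forward reaction must release methide 11 from 9, add the enamine of 10 through its hydroxylated carbon with facial control, and close ketone 12 onto O4'.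

9 to benzylic alcohol 7 and sulfinate 8, and 7 to aldehyde 6. The sulfone is the bench-stable store of the methide. It comes from acid-promoted substitution of the benzylic alcohol by 8, and the alcohol comes from hydride reduction of 6.

6 to 4 to 2 to 1. The substitution pattern of ring B is taken from the starting material instead of from an electrophilic bromination. In 1 the bromine already sits next to the oxygen that becomes O2', and fluorine marks the carbon that becomes C4'. After benzylation (2), the only hydrogen flanked by fluorine and oxygen is removed by a lithium amide and replaced by the formyl carbon, the future C4'' (4). The formyl group then activates the fluorine for replacement by oxygen (6). Every position is fixed by connectivity, at the price of one step more than a bromination route.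

**Alternatives that were turned down**

Alternative 1: Ring D is cut at C3'–C4'' and O4'–C2'' at the chromene oxidation level. In the forward key step 2,4-dihydroxybenzaldehyde A1 condenses at C3' with 3-methylbut-2-enal A2 under ammonium-salt catalysis, and the ortho-quinone methide formed closes by oxa-6π electrocyclisation to 5-hydroxy-2,2-dimethyl-2H-chromene-6-carbaldehyde A3.
- For: one step from two cheap compounds without protecting groups. The chelated hydroxyl next to the formyl group steers the annulation to the angular position. A 2,2-dimethylchromene is the classical substrate for salen–manganese epoxidation, after which hydride opening at the benzylic carbon gives the 3-ol.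
- Against: the stereocentre is not made in the key step. Two further redox steps are needed on an electron-rich chromene that carries a free phenol and an aldehyde. C1' ends up bearing a formyl carbon, not a leaving group, so the isoflavone has to be grown linearly (chalcone and oxidative 1,2-aryl shift, or a deoxybenzoin), with oxidants that must spare ring D.
- Comparison: on precedent and on the cost of ring D this alternative is the stronger one. The chosen strategy offers in its place ring and stereocentre in one catalytic C–C bond formation, and a bromide at C1' for a convergent coupling with a ring A/C fragment made separately.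

Alternative 2: The C4–C4a bond of ring C is cut. In the forward key step (2Z)-3-[3,5-bis(benzyloxy)phenoxy]-2-[(3S)-3,5-bis(benzyloxy)-2,2-dimethyl-3,4-dihydro-2H-chromen-6-yl]prop-2-enoic acid A4 is turned by TFAA into a mixed anhydride. This acylates the symmetric aryloxy ring ortho to the ether oxygen and closes ring C, giving the tetrabenzyl ether A5 of the target.
- For: the symmetry of ring A removes any regiochemical question, and only hydrogenolysis remains afterwards.
- Against: the step does nothing for ring D or for C3''. The complete ring B/D unit must exist beforehand and must then be elaborated, over several linear steps on the most valuable fragment, into an acrylic acid with the acid and the aryloxy group cis. The carbinol needs a fourth benzyl group because the anhydride would acylate it. The electron-rich tertiary aryl ether is exposed to a strongly acidic acylating medium.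
- Comparison: the ring closure of A4 is at least as safe as a cross-coupling, but the route is longer and less convergent, and the real problem of the target, ring D with its stereocentre, stays unsolved. The chosen strategy puts its key step exactly there.

Alternative 3: C3–C4 and O1–C2 are cut together. In the forward key step 5,7-bis(methoxymethoxy)-2,2-dimethyl-4H-1,3-benzodioxin-4-one A6 loses its ketone-derived acetal unit on photolysis or thermolysis to give a quinoketene. This adds the ring B enol ether (3S)-6-(2-methoxyethenyl)-3,5-bis(methoxymethoxy)-2,2-dimethyl-3,4-dihydro-2H-chromene A7 in a hetero-Diels–Alder reaction to give the 2-methoxyisoflavanone A8. Loss of the C2 methoxy group and acid deprotection would follow.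
- For: convergent, two bonds in one metal-free step, and all protecting groups fall in one acidic operation.
- Against: acylketenes of this kind are trapped far more readily by heteroatom nucleophiles than by a β-aryl enol ether. Competing [2+2] addition, ketene dimerisation and photochemistry of the styrenyl ether are to be expected. A7 again needs a formyl group at C1' and the finished ring D with its stereocentre.
- Comparison: the convergence is equal to that of the chosen route, but the chosen route joins the halves by a coupling with broad use for isoflavones, and keeps its uncertainty in the step that also creates the stereocentre.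

Key step: step 6

Assumption: the (1R,2R) enantiomer of the primary amine–thiourea catalyst is taken as the one that exposes the Si face of the enamine carbon (the face that leads to 3S); if the sense of induction is the reverse, the (1S,2S) enantiomer is used and nothing else changes.

**Route**

Step 1
Reactants: 1 2-bromo-5-fluorophenol
Product: 2 2-(benzyloxy)-1-bromo-4-fluorobenzene
Conditions: BnBr, K2CO3, DMF, rt
Reagents that add atoms: benzyl bromide, BrCc1ccccc1
Why: Williamson etherification of the phenoxide; the aryl bromide and aryl fluoride are inert to carbonate, and the benzyl group marks this oxygen as O2' for the whole route.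

Step 2
Reactants: 2 2-(benzyloxy)-1-bromo-4-fluorobenzene
Product: 4 2-(benzyloxy)-3-bromo-6-fluorobenzaldehyde, via aryllithium 3 (not isolated)
Conditions: LiN(iPr)2, THF, −78 °C; DMF, −78 °C to 0 °C; aq. NH4Cl
Reagents that add atoms: N,N-dimethylformamide, CN(C)C=O
Why: Directed ortho-lithiation: the hydrogen flanked by fluorine and the benzyloxy oxygen is by far the most acidic, a lithium amide at −78 °C removes it without bromine–lithium exchange or loss of LiF, and DMF formylates the aryllithium.

Step 3
Reactants: 4 2-(benzyloxy)-3-bromo-6-fluorobenzaldehyde
Product: 6 2-(benzyloxy)-3-bromo-6-hydroxybenzaldehyde, via sulfonylethyl aryl ether 5 (not isolated)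
Conditions: MeSO2CH2CH2OH, NaH, DMF, 0 °C to rt; aq. HCl
Reagents that add atoms: 2-(methylsulfonyl)ethanol, CS(=O)(=O)CCO
Why: Nucleophilic aromatic substitution of the fluoride ortho to the formyl group (and para to bromine) by the alkoxide, followed by E1cB loss of methyl vinyl sulfone from ether 5 under the excess base; the phenoxide released deactivates the ring, so the reaction stops there.

Step 4
Reactants: 6 2-(benzyloxy)-3-bromo-6-hydroxybenzaldehyde
Product: 7 3-(benzyloxy)-4-bromo-2-(hydroxymethyl)phenol
Conditions: NaBH4, THF–MeOH, 0 °C; aq. NH4Cl
Reagents that add atoms: none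
Why: Hydride reduction of the aldehyde; bromide and benzyl ether are untouched, and the work-up is kept near neutral because the 2,6-dioxygenated benzylic alcohol ionises easily.

Step 5
Reactants: 7 3-(benzyloxy)-4-bromo-2-(hydroxymethyl)phenol; 8 sodium 4-methylbenzenesulfinate
Product: 9 3-(benzyloxy)-4-bromo-2-[(4-methylbenzenesulfonyl)methyl]phenol
Conditions: 8 (2 equiv), HCO2H–H2O, rt
Reagents that add atoms: none
Why: Acid-promoted ionisation of the benzylic alcohol (cation stabilised by the ortho hydroxyl and ortho alkoxy groups) and S-alkylation of the sulfinate give the sulfone, the stable store of the methide; excess sulfinate suppresses self-condensation of the electron-rich arene.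

Step 6
Reactants: 9 3-(benzyloxy)-4-bromo-2-[(4-methylbenzenesulfonyl)methyl]phenol; 10 hydroxyacetone
Product: 13 (3S)-5-(benzyloxy)-6-bromo-2-methyl-3,4-dihydro-2H-chromene-2,3-diol, via ortho-quinone methide 11 (not isolated), via open-chain hydroxy ketone 12 (not isolated)
Conditions: 10 (5 equiv), 1-[(1R,2R)-2-aminocyclohexyl]-3-[3,5-bis(trifluoromethyl)phenyl]thiourea (20 mol%), aq. Na2CO3, toluene, 0 °C to rt
Reagents that add atoms: none
Why: Carbonate deprotonates the phenol of 9 and the phenoxide expels sulfinate (E1cB) to give methide 11, which can only be conjugated to O4' because O2' is benzylated, and whose electrophilicity is tempered by the benzyloxy group on the dienone. The primary amine condenses with 10 on the hydroxylated side to the (Z)-enamine, held by an N–H···O hydrogen bond, and its α-carbon adds 1,4 to the exocyclic methide carbon, forming C4''–C3''. Hydrolysis of the iminium ion frees ketone 12 and the catalyst, and the regenerated phenol O4' adds to the ketone carbon in a 6-exo-trig hemiketalisation that forms O4'–C2'' and closes ring D. The closest known reaction type is the amine-catalysed enantioselective Michael addition and hemiacetalisation of aldehydes and ketones with ortho-quinone methides released by base from 2-(sulfonylalkyl)phenols; an α-hydroxy ketone and a methide without a substituent on its exocyclic carbon are new partners within that class. C3'' is the only controlled stereocentre and is set by the catalyst: the thiourea binds the methide oxygen while the cyclohexane backbone covers one enamine face, so that the electrophile is delivered to the Si face and the S carbinol should result. C2'' forms as a mixture of hemiketal epimers, which is of no consequence because this carbon later becomes the CMe2 group. The step needs regioselective enamine formation (secured by the hydroxyl hydrogen bond), a single methide regioisomer (secured by the benzyl ether) and addition faster than methide dimerisation or alkylation of the amine (favoured by slow biphasic release of 11 and the excess of 10).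

Step 7
Reactants: 13 (3S)-5-(benzyloxy)-6-bromo-2-methyl-3,4-dihydro-2H-chromene-2,3-diol
Product: 14 (3S)-5-(benzyloxy)-6-bromo-2-methoxy-2-methyl-3,4-dihydro-2H-chromen-3-ol
Conditions: MeOH, PPTS (cat.), 3 Å MS, rt; concentration
Reagents that add atoms: methanol, CO
Why: Acid-catalysed exchange of the hemiketal hydroxyl for methoxy through the cyclic oxocarbenium ion (ketose glycosidation type); both C2 epimers and any open-chain 12 converge on the cyclic ketal, and C3 is not part of the reacting centre.

Step 8
Reactants: 14 (3S)-5-(benzyloxy)-6-bromo-2-methoxy-2-methyl-3,4-dihydro-2H-chromen-3-ol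
Product: 15 (3S)-5-(benzyloxy)-6-bromo-2,2-dimethyl-3,4-dihydro-2H-chromen-3-ol
Conditions: AlMe3 (4 equiv), CH2Cl2, −78 °C to rt; aq. potassium sodium tartrate
Reagents that add atoms: trimethylaluminium, C[Al](C)C
Why: Lewis acid-mediated substitution of a ketal by an organoaluminium reagent: AlMe3 first forms the C3 aluminium alkoxide, further reagent complexes the more basic exocyclic methoxy oxygen, which leaves to give the ring oxocarbenium ion, and methyl is transferred to C2. C2 becomes the non-stereogenic CMe2 carbon and C3 keeps its S configuration because no bond to it is broken.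

Step 9
Reactants: 15 (3S)-5-(benzyloxy)-6-bromo-2,2-dimethyl-3,4-dihydro-2H-chromen-3-ol
Product: 16 (3S)-5-(benzyloxy)-2,2-dimethyl-6-(4,4,5,5-tetramethyl-1,3,2-dioxaborolan-2-yl)-3,4-dihydro-2H-chromen-3-ol
Conditions: B2pin2, PdCl2(dppf), KOAc, 1,4-dioxane, 85 °C
Reagents that add atoms: bis(pinacolato)diboron, CC1(C)OB(OC1(C)C)B1OC(C)(C)C(C)(C)O1
Why: Miyaura borylation: oxidative addition of zerovalent palladium into the C–Br bond, acetate-assisted transmetalation with the diboron and reductive elimination; the weak base leaves the free alcohol and the benzyl ether alone and suppresses biaryl homocoupling.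

Step 10
Reactants: 17 2,4,6-trihydroxyacetophenone
Product: 18 1-[2,4-bis(benzyloxy)-6-hydroxyphenyl]ethan-1-one
Conditions: BnBr (2.1 equiv), K2CO3, DMF, rt
Reagents that add atoms: benzyl bromide, BrCc1ccccc1
Why: Williamson etherification of two phenols; the third hydroxyl stays free because it is hydrogen-bonded to the acetyl carbonyl and is the least nucleophilic once two equivalents of halide are consumed.

Step 11
Reactants: 18 1-[2,4-bis(benzyloxy)-6-hydroxyphenyl]ethan-1-one
Product: 19 (2E)-1-[2,4-bis(benzyloxy)-6-hydroxyphenyl]-3-(dimethylamino)prop-2-en-1-one
Conditions: Me2NCH(OMe)2, toluene, 90 °C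
Reagents that add atoms: N,N-dimethylformamide dimethyl acetal, COC(OC)N(C)C
Why: Condensation of the methyl ketone with the amide acetal gives the (E)-enaminone, whose new carbon becomes C2 of the chromone.

Step 12
Reactants: 19 (2E)-1-[2,4-bis(benzyloxy)-6-hydroxyphenyl]-3-(dimethylamino)prop-2-en-1-one
Product: 20 5,7-bis(benzyloxy)-3-iodo-4H-chromen-4-one
Conditions: I2, CHCl3, rt; aq. Na2S2O3/NaHCO3
Reagents that add atoms: iodine, II
Why: Iodocyclisation of a 2-hydroxyaryl enaminone: iodine attacks the enaminone α-carbon, the chelated phenol closes onto the iminium carbon and dimethylamine is lost, giving the 3-iodochromone directly.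

Step 13
Reactants: 16 (3S)-5-(benzyloxy)-2,2-dimethyl-6-(4,4,5,5-tetramethyl-1,3,2-dioxaborolan-2-yl)-3,4-dihydro-2H-chromen-3-ol; 20 5,7-bis(benzyloxy)-3-iodo-4H-chromen-4-one
Product: 21 5,7-bis(benzyloxy)-3-[(3S)-5-(benzyloxy)-3-hydroxy-2,2-dimethyl-3,4-dihydro-2H-chromen-6-yl]-4H-chromen-4-one
Conditions: PdCl2(dppf) (5 mol%), K3PO4, 1,4-dioxane–H2O, 80 °C
Reagents that add atoms: none
Why: Suzuki–Miyaura coupling: the C–I bond of the 3-iodochromone adds quickly to palladium, phosphate activates the boronate for transmetalation and reductive elimination forms C3–C1'; the base is mild enough for the chromone and no stereocentre is touched.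

Step 14
Reactants: 21 5,7-bis(benzyloxy)-3-[(3S)-5-(benzyloxy)-3-hydroxy-2,2-dimethyl-3,4-dihydro-2H-chromen-6-yl]-4H-chromen-4-one
Product: 22 5,7-dihydroxy-3-[(3S)-3,5-dihydroxy-2,2-dimethyl-3,4-dihydro-2H-chromen-6-yl]-4H-chromen-4-one
Conditions: H2 (1 atm), 10% Pd/C, EtOAc–MeOH, rt, stopped at full debenzylation
Reagents that add atoms: none
Why: Hydrogenolysis of the three aryl benzyl ethers; the C–O bonds of ring D are not benzylic and stay, and the chromone C2=C3 bond is reduced only slowly under these conditions.

**Compound list**

1 | 2-bromo-5-fluorophenol | Oc1cc(F)ccc1Br | starting material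
2 | 2-(benzyloxy)-1-bromo-4-fluorobenzene | Fc1ccc(Br)c(OCc2ccccc2)c1 | intermediate
3 | [2-(benzyloxy)-3-bromo-6-fluorophenyl]lithium | [Li]c1c(F)ccc(Br)c1OCc1ccccc1 | intermediate (not isolated)
4 | 2-(benzyloxy)-3-bromo-6-fluorobenzaldehyde | O=Cc1c(F)ccc(Br)c1OCc1ccccc1 | intermediate
5 | 2-(benzyloxy)-3-bromo-6-[2-(methanesulfonyl)ethoxy]benzaldehyde | CS(=O)(=O)CCOc1ccc(Br)c(OCc2ccccc2)c1C=O | intermediate (not isolated)
6 | 2-(benzyloxy)-3-bromo-6-hydroxybenzaldehyde | O=Cc1c(O)ccc(Br)c1OCc1ccccc1 | intermediate
7 | 3-(benzyloxy)-4-bromo-2-(hydroxymethyl)phenol | OCc1c(O)ccc(Br)c1OCc1ccccc1 | intermediate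
8 | sodium 4-methylbenzenesulfinate | [Na+].Cc1ccc(cc1)S(=O)[O-] | starting material
9 | 3-(benzyloxy)-4-bromo-2-[(4-methylbenzenesulfonyl)methyl]phenol | Cc1ccc(cc1)S(=O)(=O)Cc1c(O)ccc(Br)c1OCc1ccccc1 | intermediate
10 | hydroxyacetone | CC(=O)CO | starting material
11 | 5-(benzyloxy)-4-bromo-6-methylidenecyclohexa-2,4-dien-1-one | C=C1C(=O)C=CC(Br)=C1OCc1ccccc1 | intermediate (not isolated)
12 | (3S)-4-[2-(benzyloxy)-3-bromo-6-hydroxyphenyl]-3-hydroxybutan-2-one | CC(=O)[C@@H](O)Cc1c(O)ccc(Br)c1OCc1ccccc1 | intermediate (not isolated)
13 | (3S)-5-(benzyloxy)-6-bromo-2-methyl-3,4-dihydro-2H-chromene-2,3-diol (mixture of C2 epimers) | CC1(O)Oc2ccc(Br)c(OCc3ccccc3)c2C[C@@H]1O | intermediate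
14 | (3S)-5-(benzyloxy)-6-bromo-2-methoxy-2-methyl-3,4-dihydro-2H-chromen-3-ol (mixture of C2 epimers) | COC1(C)Oc2ccc(Br)c(OCc3ccccc3)c2C[C@@H]1O | intermediate
15 | (3S)-5-(benzyloxy)-6-bromo-2,2-dimethyl-3,4-dihydro-2H-chromen-3-ol | CC1(C)Oc2ccc(Br)c(OCc3ccccc3)c2C[C@@H]1O | intermediate
16 | (3S)-5-(benzyloxy)-2,2-dimethyl-6-(4,4,5,5-tetramethyl-1,3,2-dioxaborolan-2-yl)-3,4-dihydro-2H-chromen-3-ol | CC1(C)Oc2ccc(B3OC(C)(C)C(C)(C)O3)c(OCc3ccccc3)c2C[C@@H]1O | intermediate
17 | 2,4,6-trihydroxyacetophenone | CC(=O)c1c(O)cc(O)cc1O | starting material
18 | 1-[2,4-bis(benzyloxy)-6-hydroxyphenyl]ethan-1-one | CC(=O)c1c(O)cc(OCc2ccccc2)cc1OCc1ccccc1 | intermediate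
19 | (2E)-1-[2,4-bis(benzyloxy)-6-hydroxyphenyl]-3-(dimethylamino)prop-2-en-1-one | CN(C)/C=C/C(=O)c1c(O)cc(OCc2ccccc2)cc1OCc1ccccc1 | intermediate
20 | 5,7-bis(benzyloxy)-3-iodo-4H-chromen-4-one | O=c1c(I)coc2cc(OCc3ccccc3)cc(OCc3ccccc3)c12 | intermediate
21 | 5,7-bis(benzyloxy)-3-[(3S)-5-(benzyloxy)-3-hydroxy-2,2-dimethyl-3,4-dihydro-2H-chromen-6-yl]-4H-chromen-4-one | CC1(C)Oc2ccc(-c3coc4cc(OCc5ccccc5)cc(OCc5ccccc5)c4c3=O)c(OCc3ccccc3)c2C[C@@H]1O | intermediate
22 | 5,7-dihydroxy-3-[(3S)-3,5-dihydroxy-2,2-dimethyl-3,4-dihydro-2H-chromen-6-yl]-4H-chromen-4-one | CC1(C)Oc2ccc(-c3coc4cc(O)cc(O)c4c3=O)c(O)c2C[C@@H]1O | target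

**Step count and least certain steps**

Total step count: 14. Longest linear sequence: 11 steps (steps 1 to 9, 13 and 14, from 1); the chromone branch (steps 10 to 12) joins at step 13.

Step 6 (key step). The methide 11 has no substituent on its exocyclic carbon, so it is short-lived. Dimerisation, irreversible N-alkylation of the primary amine and O-alkylation by water or by the hydroxyl of 10 can outrun the enamine addition. The sulfinate may also leave too slowly at low temperature. With no substituent on the methide carbon to help organise the transition state, facial control may be incomplete, and the open-chain α-hydroxy ketone can lose optical purity by enolisation if it stays long in the basic mixture. Fallback (a different construction of ring D): from aldehyde 6, addition of 2-methylprop-1-enylmagnesium bromide (excess, THF, 0 °C) gives 3-(benzyloxy)-4-bromo-2-(1-hydroxy-3-methylbut-2-en-1-yl)phenol F1. Heating in toluene with a trace of acid dehydrates it to a vinyl ortho-quinone methide that closes by oxa-6π electrocyclisation to 5-(benzyloxy)-6-bromo-2,2-dimethyl-2H-chromene F2. Jacobsen epoxidation (NaOCl, (S,S)-N,N'-bis(3,5-di-tert-butylsalicylidene)cyclohexane-1,2-diaminomanganese chloride, 4-phenylpyridine N-oxide, CH2Cl2, 0 °C; the catalyst enantiomer is the one expected, by analogy with other 2,2-dimethylchromenes, to give the S,S epoxide) should give (3S,4S)-5-(benzyloxy)-6-bromo-3,4-epoxy-2,2-dimethylchromane F3. LiAlH4 (THF, 0 °C) opens the epoxide at the benzylic C4, and the route is rejoined at 15.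

Step 8. The aryloxide of ring D is a good leaving group, so the ketal may ionise by endocyclic C–O cleavage, after which methylation of the acyclic oxocarbenium ion would leave ring D open. The ring oxocarbenium ion may also lose a proton towards C3 to an enol ether, which would erase the stereocentre. Fallback: from 13 (in equilibrium with 12), excess MeMgBr (THF, −78 °C to 0 °C) adds to the ketone to give 3-(benzyloxy)-4-bromo-2-[(2S)-2,3-dihydroxy-3-methylbutyl]phenol F4. Catalytic p-toluenesulfonic acid in toluene then closes ring D by attack of the phenol on the tertiary carbocation (the classical Grignard and cyclodehydration route to 2,2-dimethylchromans), and the route is rejoined at 15. C3'' is not part of either reacting centre.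

Step 3. The formyl group is exposed to a strong base and an alkoxide, so addition to the aldehyde or incomplete elimination of the sulfonylethyl group may lower the conversion. Fallback: from 4, 4-methoxybenzyl alcohol and potassium tert-butoxide (KOtBu, THF, 0 °C) displace the fluoride to give 2-(benzyloxy)-3-bromo-6-[(4-methoxyphenyl)methoxy]benzaldehyde F5. Trifluoroacetic acid in CH2Cl2 (0 °C) then removes the 4-methoxybenzyl group selectively beside the benzyl ether, and the route is rejoined at 6.

Step 13 (with step 9). The boronate is electron-rich and carries an ortho alkoxy group, so protodeboronation under aqueous base can compete with transmetalation, and the base can open the chromone ring. Fallback: from 15, stannylation with Me3SnSnMe3 and Pd(PPh3)4 (toluene, 100 °C) gives (3S)-5-(benzyloxy)-2,2-dimethyl-6-(trimethylstannyl)-3,4-dihydro-2H-chromen-3-ol F6. A base-free Stille coupling with 20 (Pd(PPh3)4, CuI, DMF, 60 °C) rejoins the route at 21.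

Step 14. Over-reduction of the chromone C2=C3 bond to the isoflavanone may set in before the third benzyl group is gone. Fallback: from 21, BCl3 with pentamethylbenzene as benzyl-cation scavenger (CH2Cl2, −78 °C) cleaves the three aryl benzyl ethers without hydrogen and arrives directly at 22. No new compound lies on this way.

**Further compounds**

F1 | step 6 | 3-(benzyloxy)-4-bromo-2-(1-hydroxy-3-methylbut-2-en-1-yl)phenol | CC(C)=CC(O)c1c(O)ccc(Br)c1OCc1ccccc1
F2 | step 6 | 5-(benzyloxy)-6-bromo-2,2-dimethyl-2H-chromene | CC1(C)C=Cc2c(OCc3ccccc3)c(Br)ccc2O1
F3 | step 6 | (3S,4S)-5-(benzyloxy)-6-bromo-3,4-epoxy-2,2-dimethylchromane | CC1(C)Oc2ccc(Br)c(OCc3ccccc3)c2[C@@H]2O[C@@H]21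
F4 | step 8 | 3-(benzyloxy)-4-bromo-2-[(2S)-2,3-dihydroxy-3-methylbutyl]phenol | CC(C)(O)[C@@H](O)Cc1c(O)ccc(Br)c1OCc1ccccc1
F5 | step 3 | 2-(benzyloxy)-3-bromo-6-[(4-methoxyphenyl)methoxy]benzaldehyde | COc1ccc(COc2ccc(Br)c(OCc3ccccc3)c2C=O)cc1
F6 | step 13 | (3S)-5-(benzyloxy)-2,2-dimethyl-6-(trimethylstannyl)-3,4-dihydro-2H-chromen-3-ol | CC1(C)Oc2ccc([Sn](C)(C)C)c(OCc3ccccc3)c2C[C@@H]1O
F0 | step 14 | none | none
A1 | alternative 1 | 2,4-dihydroxybenzaldehyde | O=Cc1ccc(O)cc1O
A2 | alternative 1 | 3-methylbut-2-enal | CC(C)=CC=O
A3 | alternative 1 | 5-hydroxy-2,2-dimethyl-2H-chromene-6-carbaldehyde | CC1(C)C=Cc2c(O)c(C=O)ccc2O1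
A4 | alternative 2 | (2Z)-3-[3,5-bis(benzyloxy)phenoxy]-2-[(3S)-3,5-bis(benzyloxy)-2,2-dimethyl-3,4-dihydro-2H-chromen-6-yl]prop-2-enoic acid | O=C(O)/C(=C\Oc1cc(OCc2ccccc2)cc(OCc2ccccc2)c1)c1ccc2OC(C)(C)[C@@H](OCc3ccccc3)Cc2c1OCc1ccccc1
A5 | alternative 2 | 5,7-bis(benzyloxy)-3-[(3S)-3,5-bis(benzyloxy)-2,2-dimethyl-3,4-dihydro-2H-chromen-6-yl]-4H-chromen-4-one | CC1(C)Oc2ccc(-c3coc4cc(OCc5ccccc5)cc(OCc5ccccc5)c4c3=O)c(OCc3ccccc3)c2C[C@@H]1OCc1ccccc1
A6 | alternative 3 | 5,7-bis(methoxymethoxy)-2,2-dimethyl-4H-1,3-benzodioxin-4-one | CC1(C)OC(=O)c2c(OCOC)cc(OCOC)cc2O1
A7 | alternative 3 | (3S)-6-(2-methoxyethenyl)-3,5-bis(methoxymethoxy)-2,2-dimethyl-3,4-dihydro-2H-chromene | COC=Cc1ccc2OC(C)(C)[C@@H](OCOC)Cc2c1OCOC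
A8 | alternative 3 | 3-[(3S)-3,5-bis(methoxymethoxy)-2,2-dimethyl-3,4-dihydro-2H-chromen-6-yl]-2-methoxy-5,7-bis(methoxymethoxy)-2,3-dihydro-4H-chromen-4-one | CC1(C)Oc2ccc(C3C(OC)Oc4cc(OCOC)cc(OCOC)c4C3=O)c(OCOC)c2C[C@@H]1OCOC
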